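1. At early times the dusk run reads 0.293 mM min⁻¹ of left-handed product over its first 15.0 min. The midnight run, with half the substrate, reads 0.250 mM min⁻¹ over its first 12.0 min. No earlier run changes the charge of free catalyst, so the proportionality of the rate to the catalyst at work, with substrate and reagent held fixed, is my assumption and no reading of these runs.

| run | time / min | left-handed product / % |
|---|---|---|
| dusk | 6.00 | 1.6 |
| dusk | 15.0 | 4.4 |
| dusk | 20.0 | 6.1 |
| dusk | 25.0 | 6.9 |
| midnight | 12.0 | 6.0 |
| midnight | 30.0 | 13.3 |
| midnight | 60.0 | 22.5 |
| midnight | 90.0 | 30.2 |

(standard deviation of a reading: 0.3 percentage points)

2. The flask and the questions: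

the same everywhere: free catalyst 0.25 mM; impurity 35 µM

|  | left-handed substrate | right-handed substrate | reagent | remark |
|---|---|---|---|---|
| dusk | 0.050 M | 0.050 M | 0.10 M | the very flask that is asked about, followed so far |
| midnight | 0.025 M | 0.025 M | 0.10 M | run made earlier |
| flask | 0.050 M | 0.050 M | 0.100 M |  |

* factor on the rate of making left-handed product when 50% of the left-handed substrate and right-handed substrate together are converted if reagent is charged twice over
* factor on the rate when 50% of the left-handed substrate and right-handed substrate together are converted if free catalyst is charged at 0.050 mM instead

- free catalyst is single-handed; left-handed substrate and right-handed substrate are mirror images of each other, charged as a racemate, each of them at the stated concentration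
- no earlier run changes the charge of free catalyst; that part of a forecast is a guess
- no earlier run changes the charge of reagent; that part of a forecast is a guess

3. A first answer for the lower catalyst charge takes the charges as they stand: 0.200. Going round again brings in c(impurity) = 35 µM. If each impurity removes one catalyst, what counts is live catalyst, the charge of free catalyst minus the charge of impurity: 0.215 mM in the flask. At the lower charge it is 0.0150 mM. My reckoned factor is 0.0698. No earlier run changes reagent, so live catalyst gives no figure for doubling it.

4. The forecast gives 1.9 for doubled reagent, with a range of 1 to 3.1. For the lower catalyst charge it gives 0.09, with a range of 0.05 to 0.21, which differs from my 0.0698. On the impurity it says: “I lean towards poisoning.”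

5. The simulation gives 2.70 for doubled reagent, above the forecast, and 0.0705 for the lower catalyst charge, below the forecast.

    reagent + catalyst intermediate A → free catalyst + left-handed product (k = 0.410 M⁻¹ s⁻¹)
    free catalyst + impurity → spent catalyst (k = 1700 M⁻¹ s⁻¹)
    free catalyst + left-handed substrate ⇌ catalyst intermediate A (K = 240 M⁻¹, k = 7.80 M⁻¹ s⁻¹)
    free catalyst + right-handed substrate ⇌ catalyst intermediate B (K = 92.0 M⁻¹, k = 2.10 M⁻¹ s⁻¹)
    reagent ⇌ dormant form (K = 0.460, k = 2.40 × 10⁻⁴ s⁻¹)
    reagent + catalyst intermediate B → free catalyst + right-handed product (k = 0.170 M⁻¹ s⁻¹)

The apparent order in reagent at 50% conversion is 1.9, and the falling back of catalyst intermediate B to free catalyst and right-handed substrate is one part of what holds it there: without that step it is 2.4. In the flask, impurity stands at 0% of its charge by 0.150 h, and spent catalyst stands at 14.0% of the catalyst charged at 1.50 h. The charges give 14.0%. A second flask is the same run with the path from free catalyst and impurity to spent catalyst removed, and for it live catalyst gives a factor of 1.16. The loss of catalyst to impurity is one part of what holds the rate down: at 50% conversion that run stands at 1.16 times the actual rate.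

All runs are calculated from invented constants, and the scatter is random.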